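**Retrosynthetic overview**

1. The chain (numbered C1 lactone carbonyl to C24 carboxyl carbon, C16' = hydroxymethyl carbon) is cut once, at C11–C12, into a C1–C11 primary iodide (lactone masked as a lactol isopropyl acetal) and a C12–C24 (12E,14E)-iododiene carboxylic acid. They are joined late by a B-alkyl Suzuki–Miyaura coupling, after which only acetal hydrolysis, one double oxidation and desilylation remain.
2. Enabling feature: C11 is an unfunctionalised primary CH2 whose only branch is the C10 methyl stereocentre (no β-heteroatom to eliminate), and C12 is the unsubstituted terminal CH of the C12=C13–C14=C15 diene. The same motif CH(CH3)–CH2–alkene recurs at C20–C23, so both halves start from (R)-Roche ester and both junctions are sp3–sp2 couplings.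
3. Left half: the 8Z alkene by iodo-olefination and Suzuki coupling, C4/C5 by anti-crotylboration of a dienal, ring A (O–C1–C2=C3–C4–C5) by ring-closing metathesis, then lactone to lactol acetal.
4. Right half: the 22E enoate by Negishi coupling with an (E)-enol triflate, C18/C19 by a second anti-crotylboration, C16 by an Evans aldol of a crotonyl imide whose carbonyl becomes C16', the diene by cross-metathesis and Takai olefination.
5. Ring order: ring A is the only ring made (step 7, before the union).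

Key step: step 25

Remark: the target has a 4,5-trans lactone and an all-anti C18–C20 triad, so both crotylations are anti-selective; the acetal carbon of every lactol or lactol ether intermediate is carried as an anomeric mixture and written without a descriptor, because it becomes the lactone carbonyl.

**Left half (C1–C11)**

Step 1
Reactants: 1 methyl (2R)-3-hydroxy-2-methylpropanoate
Product: 2 methyl (2R)-3-[(tert-butyldiphenylsilyl)oxy]-2-methylpropanoate
Conditions: TBDPSCl, imidazole, DMF, 0 °C → rt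
Reagents that add atoms: tert-butyl(chloro)diphenylsilane, CC(C)(C)[Si](Cl)(c1ccccc1)c1ccccc1
Why: Imidazole-mediated silyl ether formation at the primary alcohol; the purchased stereocentre (future C10) is not touched.

Step 2
Reactants: 2 methyl (2R)-3-[(tert-butyldiphenylsilyl)oxy]-2-methylpropanoate
Product: 3 (2R)-3-[(tert-butyldiphenylsilyl)oxy]-2-methylpropanal
Conditions: DIBAL-H (1.1 equiv), CH2Cl2, −78 °C; aq. potassium sodium tartrate
Reagents that add atoms: none
Why: Low-temperature DIBAL-H partial reduction of an ester stops at the aluminium hemiacetal and should give the aldehyde on work-up without epimerising the α-centre.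

Step 3
Reactants: 3 (2R)-3-[(tert-butyldiphenylsilyl)oxy]-2-methylpropanal; 4 propyltriphenylphosphonium bromide
Product: 7 tert-butyl{[(2S,3Z)-4-iodo-2-methylhex-3-en-1-yl]oxy}diphenylsilane, via (1-iodopropyl)triphenylphosphonium iodide 5 (not isolated), via (1-iodopropylidene)triphenylphosphorane 6 (not isolated)
Conditions: 4, n-BuLi, THF, 0 °C; I2, −78 °C; NaHMDS, −20 °C; then 3, −78 → −20 °C
Reagents that add atoms: iodine, II
Why: Stork–Zhao-type Wittig olefination with the α-iodo ylide should give the (Z)-trisubstituted vinyl iodide (iodine cis to the branched chain) under kinetic control.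

Step 4
Reactants: 7 tert-butyl{[(2S,3Z)-4-iodo-2-methylhex-3-en-1-yl]oxy}diphenylsilane; 8 2-[(1E)-3,3-diethoxyprop-1-en-1-yl]-4,4,5,5-tetramethyl-1,3,2-dioxaborolane
Product: 10 (2E,4Z,6S)-7-[(tert-butyldiphenylsilyl)oxy]-4-ethyl-6-methylhepta-2,4-dienal, via dienal diethyl acetal 9 (not isolated)
Conditions: Pd(dppf)Cl2 (5 mol %), aq. K3PO4, THF, 50 °C; then 1 M HCl, THF, 0 °C
Reagents that add atoms: water, O
Why: Suzuki–Miyaura alkenyl–alkenyl coupling proceeds with retention at both partners, so C7 ends up cis to C10 (8Z) with the 6E alkene intact, and mild acetal hydrolysis then frees the aldehyde.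

Step 5
Reactants: 10 (2E,4Z,6S)-7-[(tert-butyldiphenylsilyl)oxy]-4-ethyl-6-methylhepta-2,4-dienal
Product: 11 (3S,4R,5E,7Z,9S)-10-[(tert-butyldiphenylsilyl)oxy]-7-ethyl-3,9-dimethyldeca-1,5,7-trien-4-ol
Conditions: trans-2-butene, KOt-Bu, n-BuLi, THF, −78 → −45 °C; (−)-Ipc2BOMe, −78 °C; BF3·OEt2; then 10, −78 °C; NaOH, H2O2
Reagents that add atoms: (E)-but-2-ene, C/C=C/C
Why: Brown crotylboration through a chair Zimmerman–Traxler transition state, in which the (E)-crotyl group sets the 4,5-anti relationship and the isopinocampheyl groups from (+)-α-pinene select the aldehyde face that should give (4S,5R).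

Step 6
Reactants: 11 (3S,4R,5E,7Z,9S)-10-[(tert-butyldiphenylsilyl)oxy]-7-ethyl-3,9-dimethyldeca-1,5,7-trien-4-ol
Product: 12 (3S,4R,5E,7Z,9S)-10-[(tert-butyldiphenylsilyl)oxy]-7-ethyl-3,9-dimethyldeca-1,5,7-trien-4-yl prop-2-enoate
Conditions: acryloyl chloride, Et3N, CH2Cl2, −78 → 0 °C
Reagents that add atoms: prop-2-enoyl chloride, C=CC(=O)Cl
Why: Esterification of the secondary alcohol with an acid chloride installs the second alkene for ring closure.

Step 7
Reactants: 12 (3S,4R,5E,7Z,9S)-10-[(tert-butyldiphenylsilyl)oxy]-7-ethyl-3,9-dimethyldeca-1,5,7-trien-4-yl prop-2-enoate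
Product: 13 (5S,6R)-6-[(1E,3Z,5S)-6-[(tert-butyldiphenylsilyl)oxy]-3-ethyl-5-methylhexa-1,3-dien-1-yl]-5-methyl-5,6-dihydro-2H-pyran-2-one
Conditions: second-generation Grubbs catalyst (5 mol %), CH2Cl2, 40 °C
Reagents that add atoms: none
Why: Ring-closing metathesis between the terminal vinyl group and the acrylate closes ring A, the internal substituted diene alkenes being much less reactive towards the ruthenium carbene.

Step 8
Reactants: 13 (5S,6R)-6-[(1E,3Z,5S)-6-[(tert-butyldiphenylsilyl)oxy]-3-ethyl-5-methylhexa-1,3-dien-1-yl]-5-methyl-5,6-dihydro-2H-pyran-2-one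
Product: 15 tert-butyl{[(2S,3Z,5E)-4-ethyl-2-methyl-6-[(2R,3S)-3-methyl-6-(propan-2-yloxy)-3,6-dihydro-2H-pyran-2-yl]hexa-3,5-dien-1-yl]oxy}diphenylsilane, via lactol 14 (not isolated)
Conditions: DIBAL-H, CH2Cl2, −78 °C; aq. potassium sodium tartrate; crude lactol, i-PrOH, PPTS, rt
Reagents that add atoms: propan-2-ol, CC(C)O
Why: 1,2-Reduction of the lactone to the lactol followed by acid-catalysed acetalisation masks the electrophilic lactone before organolithium chemistry.

Step 9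
Reactants: 15 tert-butyl{[(2S,3Z,5E)-4-ethyl-2-methyl-6-[(2R,3S)-3-methyl-6-(propan-2-yloxy)-3,6-dihydro-2H-pyran-2-yl]hexa-3,5-dien-1-yl]oxy}diphenylsilane
Product: 16 (2S,3Z,5E)-4-ethyl-2-methyl-6-[(2R,3S)-3-methyl-6-(propan-2-yloxy)-3,6-dihydro-2H-pyran-2-yl]hexa-3,5-dien-1-ol
Conditions: TBAF, THF, 0 °C → rt
Reagents that add atoms: none
Why: Fluoride-mediated desilylation is basic, so the acid-labile allylic acetal should survive.

Step 10
Reactants: 16 (2S,3Z,5E)-4-ethyl-2-methyl-6-[(2R,3S)-3-methyl-6-(propan-2-yloxy)-3,6-dihydro-2H-pyran-2-yl]hexa-3,5-dien-1-ol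
Product: 17 (2R,3S)-2-[(1E,3Z,5S)-3-ethyl-6-iodo-5-methylhexa-1,3-dien-1-yl]-3-methyl-6-(propan-2-yloxy)-3,6-dihydro-2H-pyran
Conditions: I2, PPh3, imidazole, CH2Cl2, 0 °C
Reagents that add atoms: iodine, II
Why: Appel-type iodination of the primary alcohol under imidazole buffering should spare the acetal and the diene.

**Right half (C12–C24)**

Step 11
Reactants: 18 tert-butyl 3-oxobutanoate
Product: 19 tert-butyl (2E)-3-{[(trifluoromethyl)sulfonyl]oxy}but-2-enoate
Conditions: Tf2O, aq. Me4NOH, hexanes, 5 °C → rt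
Reagents that add atoms: trifluoromethanesulfonic anhydride, O=S(=O)(OS(=O)(=O)C(F)(F)F)C(F)(F)F
Why: Stereoselective enol triflation of a β-keto ester, in which the non-chelated tetramethylammonium enolate should give the (E)-enol triflate.

Step 12
Reactants: 1 methyl (2R)-3-hydroxy-2-methylpropanoate
Product: 20 methyl (2S)-3-iodo-2-methylpropanoate
Conditions: I2, PPh3, imidazole, CH2Cl2, 0 °C → rt
Reagents that add atoms: iodine, II
Why: Appel-type iodination of the primary alcohol; the stereocentre (future C20) is untouched and its descriptor changes only by priority.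

Step 13
Reactants: 20 methyl (2S)-3-iodo-2-methylpropanoate; 19 tert-butyl (2E)-3-{[(trifluoromethyl)sulfonyl]oxy}but-2-enoate
Product: 22 1-tert-butyl 6-methyl (2E,5R)-3,5-dimethylhex-2-enedioate, via alkylzinc iodide 21 (not isolated)
Conditions: Zn dust (activated with 1,2-dibromoethane and TMSCl), DMA, rt; then 19, Pd(PPh3)4 (3 mol %), THF, 40 °C
Reagents that add atoms: none
Why: Zinc insertion gives a configurationally stable β-zincio ester, and the Negishi sp3–sp2 coupling proceeds with retention of the enol triflate geometry to set the 22E trisubstituted enoate.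

Step 14
Reactants: 22 1-tert-butyl 6-methyl (2E,5R)-3,5-dimethylhex-2-enedioate
Product: 23 tert-butyl (2E,5R)-3,5-dimethyl-6-oxohex-2-enoate
Conditions: DIBAL-H (1.05 equiv), toluene, −78 °C; aq. potassium sodium tartrate
Reagents that add atoms: none
Why: Chemoselective DIBAL-H partial reduction should attack the unhindered saturated methyl ester in preference to the hindered, conjugated tert-butyl ester.

Step 15
Reactants: 23 tert-butyl (2E,5R)-3,5-dimethyl-6-oxohex-2-enoate
Product: 24 tert-butyl (2E,5R,6R,7S)-6-hydroxy-3,5,7-trimethylnona-2,8-dienoate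
Conditions: trans-2-butene, KOt-Bu, n-BuLi, THF, −78 → −45 °C; (−)-Ipc2BOMe, −78 °C; BF3·OEt2; then 23, −78 °C; NaOH, H2O2
Reagents that add atoms: (E)-but-2-ene, C/C=C/C
Why: Brown crotylboration in which the (E)-crotyl group sets the 18,19-anti relationship and reagent control from the same (−)-Ipc2B reagent should override the weak Felkin bias of the α-methyl aldehyde to give the 19,20-anti (all-anti) triad.

Step 16
Reactants: 24 tert-butyl (2E,5R,6R,7S)-6-hydroxy-3,5,7-trimethylnona-2,8-dienoate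
Product: 25 tert-butyl (2E,5R,6R,7S)-6-[(tert-butyldimethylsilyl)oxy]-3,5,7-trimethylnona-2,8-dienoate
Conditions: TBSOTf, 2,6-lutidine, CH2Cl2, −78 °C
Reagents that add atoms: tert-butyldimethylsilyl trifluoromethanesulfonate, CC(C)(C)[Si](C)(C)OS(=O)(=O)C(F)(F)F
Why: Silyl triflate protection of the hindered secondary C19 alcohol.

Step 17
Reactants: 25 tert-butyl (2E,5R,6R,7S)-6-[(tert-butyldimethylsilyl)oxy]-3,5,7-trimethylnona-2,8-dienoate
Product: 27 tert-butyl (2E,5R,6R,7R)-6-[(tert-butyldimethylsilyl)oxy]-3,5,7-trimethyl-8-oxooct-2-enoate, via vicinal diol 26 (not isolated)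
Conditions: OsO4 (2 mol %), NaIO4, 2,6-lutidine, dioxane/H2O, rt
Reagents that add atoms: osmium tetroxide, O=[Os](=O)(=O)=O; sodium periodate (terminal oxidant), [Na+].[O-]I(=O)(=O)=O
Why: Lemieux–Johnson oxidative cleavage should select the monosubstituted alkene over the electron-poor trisubstituted enoate.

Step 18
Reactants: 28 (4R)-4-benzyl-1,3-oxazolidin-2-one
Product: 29 (4R)-4-benzyl-3-[(2E)-but-2-enoyl]-1,3-oxazolidin-2-one
Conditions: n-BuLi, THF, −78 °C; (E)-but-2-enoyl chloride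
Reagents that add atoms: (E)-but-2-enoyl chloride, C/C=C/C(Cl)=O
Why: N-Acylation of the lithiated oxazolidinone.

Step 19
Reactants: 27 tert-butyl (2E,5R,6R,7R)-6-[(tert-butyldimethylsilyl)oxy]-3,5,7-trimethyl-8-oxooct-2-enoate; 29 (4R)-4-benzyl-3-[(2E)-but-2-enoyl]-1,3-oxazolidin-2-one
Product: 30 tert-butyl (2E,5R,6R,7S,8S,9R)-9-{[(4R)-4-benzyl-2-oxo-1,3-oxazolidin-3-yl]carbonyl}-6-[(tert-butyldimethylsilyl)oxy]-8-hydroxy-3,5,7-trimethylundeca-2,10-dienoate
Conditions: 29, Bu2BOTf, Et3N, CH2Cl2, −78 → 0 °C; then 27, −78 → 0 °C; pH 7 buffer, MeOH, H2O2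
Reagents that add atoms: none
Why: Evans syn-aldol of the boron dienolate of the crotonyl imide, which reacts at its α-carbon through a chair transition state so that the (R)-benzyl auxiliary sets C16 (and the temporary C17 carbinol) by reagent control.

Step 20
Reactants: 30 tert-butyl (2E,5R,6R,7S,8S,9R)-9-{[(4R)-4-benzyl-2-oxo-1,3-oxazolidin-3-yl]carbonyl}-6-[(tert-butyldimethylsilyl)oxy]-8-hydroxy-3,5,7-trimethylundeca-2,10-dienoate
Product: 31 tert-butyl (2E,5R,6R,7S,8R,9S)-6-[(tert-butyldimethylsilyl)oxy]-8-hydroxy-9-(hydroxymethyl)-3,5,7-trimethylundeca-2,10-dienoate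
Conditions: LiBH4, MeOH (1 equiv), THF, 0 °C
Reagents that add atoms: none
Why: Reductive removal of the auxiliary with LiBH4 turns the imide carbonyl into the C16' hydroxymethyl group and should leave the tert-butyl enoate alone.

Step 21
Reactants: 31 tert-butyl (2E,5R,6R,7S,8R,9S)-6-[(tert-butyldimethylsilyl)oxy]-8-hydroxy-9-(hydroxymethyl)-3,5,7-trimethylundeca-2,10-dienoate
Product: 32 tert-butyl (2E,5R,6R,7S,8R,9S)-6-[(tert-butyldimethylsilyl)oxy]-9-{[(tert-butyldimethylsilyl)oxy]methyl}-8-hydroxy-3,5,7-trimethylundeca-2,10-dienoate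
Conditions: TBSCl, imidazole, CH2Cl2, 0 °C
Reagents that add atoms: tert-butyl(chloro)dimethylsilane, CC(C)(C)[Si](C)(C)Cl
Why: Silylation should be selective for the primary alcohol over the hindered secondary C17 alcohol, which stays free for the late oxidation.

Step 22
Reactants: 32 tert-butyl (2E,5R,6R,7S,8R,9S)-6-[(tert-butyldimethylsilyl)oxy]-9-{[(tert-butyldimethylsilyl)oxy]methyl}-8-hydroxy-3,5,7-trimethylundeca-2,10-dienoate
Product: 33 tert-butyl (2E,5R,6R,7S,8R,9S,10E)-6-[(tert-butyldimethylsilyl)oxy]-9-{[(tert-butyldimethylsilyl)oxy]methyl}-8-hydroxy-3,5,7,11-tetramethyl-12-oxododeca-2,10-dienoate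
Conditions: methacrolein (excess), second-generation Hoveyda–Grubbs catalyst (10 mol %), CH2Cl2, 40 °C
Reagents that add atoms: 2-methylprop-2-enal, CC(=C)C=O
Why: Cross-metathesis of the terminal alkene with methacrolein should give the (E)-trisubstituted enal under thermodynamic control, the trisubstituted enoate being inert.

Step 23
Reactants: 33 tert-butyl (2E,5R,6R,7S,8R,9S,10E)-6-[(tert-butyldimethylsilyl)oxy]-9-{[(tert-butyldimethylsilyl)oxy]methyl}-8-hydroxy-3,5,7,11-tetramethyl-12-oxododeca-2,10-dienoate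
Product: 34 tert-butyl (2E,5R,6R,7S,8R,9S,10E,12E)-6-[(tert-butyldimethylsilyl)oxy]-9-{[(tert-butyldimethylsilyl)oxy]methyl}-8-hydroxy-13-iodo-3,5,7,11-tetramethyltrideca-2,10,12-trienoate
Conditions: CrCl2, CHI3, THF/dioxane, 0 °C → rt
Reagents that add atoms: iodoform, IC(I)I
Why: Takai olefination (geminal dichromium species from CHI3 and CrCl2) should convert the enal into the (E)-vinyl iodide and tolerates the free hydroxyl and the ester.

Step 24
Reactants: 34 tert-butyl (2E,5R,6R,7S,8R,9S,10E,12E)-6-[(tert-butyldimethylsilyl)oxy]-9-{[(tert-butyldimethylsilyl)oxy]methyl}-8-hydroxy-13-iodo-3,5,7,11-tetramethyltrideca-2,10,12-trienoate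
Product: 36 (2E,5R,6R,7S,8R,9S,10E,12E)-6-[(tert-butyldimethylsilyl)oxy]-9-{[(tert-butyldimethylsilyl)oxy]methyl}-8-hydroxy-13-iodo-3,5,7,11-tetramethyltrideca-2,10,12-trienoic acid, via trimethylsilyl ester C17 trimethylsilyl ether 35 (not isolated)
Conditions: TMSOTf, 2,6-lutidine, CH2Cl2, 0 °C; then MeOH, aq. citric acid, rt
Reagents that add atoms: none
Why: Silyl triflate-mediated cleavage of the tert-butyl ester (loss of isobutene) with transient silylation of the C17 hydroxyl, after which mild acidic methanolysis should free the acid and the alcohol while both TBS ethers stay.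

**Fragment union and endgame**

Step 25
Reactants: 17 (2R,3S)-2-[(1E,3Z,5S)-3-ethyl-6-iodo-5-methylhexa-1,3-dien-1-yl]-3-methyl-6-(propan-2-yloxy)-3,6-dihydro-2H-pyran; 36 (2E,5R,6R,7S,8R,9S,10E,12E)-6-[(tert-butyldimethylsilyl)oxy]-9-{[(tert-butyldimethylsilyl)oxy]methyl}-8-hydroxy-13-iodo-3,5,7,11-tetramethyltrideca-2,10,12-trienoic acid
Product: 39 (2E,5R,6R,7S,8R,9S,10E,12E,15R,16Z,18E)-6-[(tert-butyldimethylsilyl)oxy]-9-{[(tert-butyldimethylsilyl)oxy]methyl}-17-ethyl-8-hydroxy-3,5,7,11,15-pentamethyl-19-[(2R,3S)-3-methyl-6-(propan-2-yloxy)-3,6-dihydro-2H-pyran-2-yl]nonadeca-2,10,12,16,18-pentaenoic acid, via C11 alkyllithium 37 (not isolated), via lithium B-alkyl-B-methoxy-9-BBN ate complex 38 (not isolated)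
Conditions: 17, B-methoxy-9-BBN, t-BuLi (2.1 equiv), Et2O, −78 °C, then THF, → rt; then 36, Pd(dppf)Cl2 (10 mol %), AsPh3, aq. K3PO4 (3 M), DMF, rt
Reagents that add atoms: none
Why: Iodine–lithium exchange on the primary iodide gives alkyllithium 37, which is trapped at −78 °C by B-methoxy-9-BBN as ate complex 38; the precatalyst is reduced to zerovalent palladium, which inserts into the C12–I bond of 36, the primary C11 alkyl group is transferred from boron to palladium, and reductive elimination forms the C11–C12 bond. The closest known reaction type is the B-alkyl Suzuki–Miyaura coupling of 9-BBN borates, made from lithiated primary iodides, with (E)-iodoalkenes, which has close precedent for alkyl–dienyl unions in polyketides of this family. No ring is closed and no stereocentre is created: C10 sits β to boron and is untouched, and the 12E and 14E geometries are carried over from 36 because oxidative addition and reductive elimination are stereoretentive. The step needs chemoselectivity (exchange at iodine without attack on the acetal or carbolithiation of the diene, and coupling in the presence of the carboxylate and the free C17 hydroxyl) and must outrun β-hydride elimination of the alkylpalladium. The in situ borate trap at low temperature, the absence of any carbonyl group in 17, the aqueous phosphate that holds 36 as its potassium carboxylate, and the wide-bite-angle dppf ligand should secure this. In one operation the step should deliver the complete carbon skeleton with all seven stereocentres and all five acyclic alkene geometries in place.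

Step 26
Reactants: 39 (2E,5R,6R,7S,8R,9S,10E,12E,15R,16Z,18E)-6-[(tert-butyldimethylsilyl)oxy]-9-{[(tert-butyldimethylsilyl)oxy]methyl}-17-ethyl-8-hydroxy-3,5,7,11,15-pentamethyl-19-[(2R,3S)-3-methyl-6-(propan-2-yloxy)-3,6-dihydro-2H-pyran-2-yl]nonadeca-2,10,12,16,18-pentaenoic acid
Product: 40 (2E,5R,6R,7S,8R,9S,10E,12E,15R,16Z,18E)-6-[(tert-butyldimethylsilyl)oxy]-9-{[(tert-butyldimethylsilyl)oxy]methyl}-17-ethyl-8-hydroxy-19-[(2R,3S)-6-hydroxy-3-methyl-3,6-dihydro-2H-pyran-2-yl]-3,5,7,11,15-pentamethylnonadeca-2,10,12,16,18-pentaenoic acid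
Conditions: PPTS, acetone/H2O, rt
Reagents that add atoms: water, O
Why: Mild acid hydrolysis of the allylic lactol acetal should leave the TBS ethers in place.

Step 27
Reactants: 40 (2E,5R,6R,7S,8R,9S,10E,12E,15R,16Z,18E)-6-[(tert-butyldimethylsilyl)oxy]-9-{[(tert-butyldimethylsilyl)oxy]methyl}-17-ethyl-8-hydroxy-19-[(2R,3S)-6-hydroxy-3-methyl-3,6-dihydro-2H-pyran-2-yl]-3,5,7,11,15-pentamethylnonadeca-2,10,12,16,18-pentaenoic acid
Product: 41 (2E,5R,6R,7R,9S,10E,12E,15R,16Z,18E)-6-[(tert-butyldimethylsilyl)oxy]-9-{[(tert-butyldimethylsilyl)oxy]methyl}-17-ethyl-3,5,7,11,15-pentamethyl-19-[(2R,3S)-3-methyl-6-oxo-3,6-dihydro-2H-pyran-2-yl]-8-oxononadeca-2,10,12,16,18-pentaenoic acid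
Conditions: Dess–Martin periodinane, NaHCO3, CH2Cl2, 0 °C → rt
Reagents that add atoms: none
Why: Dess–Martin oxidation should convert both the lactol (to the unsaturated lactone) and the C17 carbinol (to the ketone) under buffered conditions that do not epimerise C16.

Step 28
Reactants: 41 (2E,5R,6R,7R,9S,10E,12E,15R,16Z,18E)-6-[(tert-butyldimethylsilyl)oxy]-9-{[(tert-butyldimethylsilyl)oxy]methyl}-17-ethyl-3,5,7,11,15-pentamethyl-19-[(2R,3S)-3-methyl-6-oxo-3,6-dihydro-2H-pyran-2-yl]-8-oxononadeca-2,10,12,16,18-pentaenoic acid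
Product: 42 (2E,5R,6R,7R,9S,10E,12E,15R,16Z,18E)-17-ethyl-6-hydroxy-9-(hydroxymethyl)-3,5,7,11,15-pentamethyl-19-[(2R,3S)-3-methyl-6-oxo-3,6-dihydro-2H-pyran-2-yl]-8-oxononadeca-2,10,12,16,18-pentaenoic acid (CNP0302052.3)
Conditions: HF·pyridine, pyridine, THF, 0 °C → rt
Reagents that add atoms: none
Why: Acidic fluoride desilylation of both TBS ethers should avoid retro-aldol loss of formaldehyde or β-elimination at the β-hydroxy ketone.

**Compound list**

1 | methyl (2R)-3-hydroxy-2-methylpropanoate | COC(=O)[C@H](C)CO | starting material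
2 | methyl (2R)-3-[(tert-butyldiphenylsilyl)oxy]-2-methylpropanoate | COC(=O)[C@H](C)CO[Si](c1ccccc1)(c1ccccc1)C(C)(C)C | intermediate
3 | (2R)-3-[(tert-butyldiphenylsilyl)oxy]-2-methylpropanal | O=C[C@H](C)CO[Si](c1ccccc1)(c1ccccc1)C(C)(C)C | intermediate
4 | propyltriphenylphosphonium bromide | CCC[P+](c1ccccc1)(c1ccccc1)c1ccccc1.[Br-] | starting material
5 | (1-iodopropyl)triphenylphosphonium iodide | CCC(I)[P+](c1ccccc1)(c1ccccc1)c1ccccc1.[I-] | intermediate
6 | (1-iodopropylidene)triphenylphosphorane | CCC(I)=P(c1ccccc1)(c1ccccc1)c1ccccc1 | intermediate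
7 | tert-butyl{[(2S,3Z)-4-iodo-2-methylhex-3-en-1-yl]oxy}diphenylsilane | CCC(=C/[C@H](C)CO[Si](c1ccccc1)(c1ccccc1)C(C)(C)C)/I | intermediate
8 | 2-[(1E)-3,3-diethoxyprop-1-en-1-yl]-4,4,5,5-tetramethyl-1,3,2-dioxaborolane | CCOC(OCC)/C=C/B1OC(C)(C)C(C)(C)O1 | starting material
9 | tert-butyl{[(2S,3Z,5E)-7,7-diethoxy-4-ethyl-2-methylhepta-3,5-dien-1-yl]oxy}diphenylsilane | CCC(=C/[C@H](C)CO[Si](c1ccccc1)(c1ccccc1)C(C)(C)C)/C=C/C(OCC)OCC | intermediate
10 | (2E,4Z,6S)-7-[(tert-butyldiphenylsilyl)oxy]-4-ethyl-6-methylhepta-2,4-dienal | CCC(=C/[C@H](C)CO[Si](c1ccccc1)(c1ccccc1)C(C)(C)C)/C=C/C=O | intermediate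
11 | (3S,4R,5E,7Z,9S)-10-[(tert-butyldiphenylsilyl)oxy]-7-ethyl-3,9-dimethyldeca-1,5,7-trien-4-ol | CCC(=C/[C@H](C)CO[Si](c1ccccc1)(c1ccccc1)C(C)(C)C)/C=C/[C@@H](O)[C@@H](C)C=C | intermediate
12 | (3S,4R,5E,7Z,9S)-10-[(tert-butyldiphenylsilyl)oxy]-7-ethyl-3,9-dimethyldeca-1,5,7-trien-4-yl prop-2-enoate | CCC(=C/[C@H](C)CO[Si](c1ccccc1)(c1ccccc1)C(C)(C)C)/C=C/[C@@H](OC(=O)C=C)[C@@H](C)C=C | intermediate
13 | (5S,6R)-6-[(1E,3Z,5S)-6-[(tert-butyldiphenylsilyl)oxy]-3-ethyl-5-methylhexa-1,3-dien-1-yl]-5-methyl-5,6-dihydro-2H-pyran-2-one | CCC(=C/[C@H](C)CO[Si](c1ccccc1)(c1ccccc1)C(C)(C)C)/C=C/[C@H]1OC(=O)C=C[C@@H]1C | intermediate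
14 | (5S,6R)-6-[(1E,3Z,5S)-6-[(tert-butyldiphenylsilyl)oxy]-3-ethyl-5-methylhexa-1,3-dien-1-yl]-5-methyl-5,6-dihydro-2H-pyran-2-ol (anomeric mixture) | CCC(=C/[C@H](C)CO[Si](c1ccccc1)(c1ccccc1)C(C)(C)C)/C=C/[C@H]1OC(O)C=C[C@@H]1C | intermediate
15 | tert-butyl{[(2S,3Z,5E)-4-ethyl-2-methyl-6-[(2R,3S)-3-methyl-6-(propan-2-yloxy)-3,6-dihydro-2H-pyran-2-yl]hexa-3,5-dien-1-yl]oxy}diphenylsilane | CCC(=C/[C@H](C)CO[Si](c1ccccc1)(c1ccccc1)C(C)(C)C)/C=C/[C@H]1OC(OC(C)C)C=C[C@@H]1C | intermediate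
16 | (2S,3Z,5E)-4-ethyl-2-methyl-6-[(2R,3S)-3-methyl-6-(propan-2-yloxy)-3,6-dihydro-2H-pyran-2-yl]hexa-3,5-dien-1-ol | CCC(=C/[C@H](C)CO)/C=C/[C@H]1OC(OC(C)C)C=C[C@@H]1C | intermediate
17 | (2R,3S)-2-[(1E,3Z,5S)-3-ethyl-6-iodo-5-methylhexa-1,3-dien-1-yl]-3-methyl-6-(propan-2-yloxy)-3,6-dihydro-2H-pyran | CCC(=C/[C@H](C)CI)/C=C/[C@H]1OC(OC(C)C)C=C[C@@H]1C | intermediate
18 | tert-butyl 3-oxobutanoate | CC(=O)CC(=O)OC(C)(C)C | starting material
19 | tert-butyl (2E)-3-{[(trifluoromethyl)sulfonyl]oxy}but-2-enoate | CC(C)(C)OC(=O)/C=C(\C)OS(=O)(=O)C(F)(F)F | intermediate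
20 | methyl (2S)-3-iodo-2-methylpropanoate | COC(=O)[C@H](C)CI | intermediate
21 | [(2S)-3-methoxy-2-methyl-3-oxopropyl]zinc iodide | COC(=O)[C@H](C)C[Zn]I | intermediate
22 | 1-tert-butyl 6-methyl (2E,5R)-3,5-dimethylhex-2-enedioate | COC(=O)[C@H](C)C/C(C)=C/C(=O)OC(C)(C)C | intermediate
23 | tert-butyl (2E,5R)-3,5-dimethyl-6-oxohex-2-enoate | O=C[C@H](C)C/C(C)=C/C(=O)OC(C)(C)C | intermediate
24 | tert-butyl (2E,5R,6R,7S)-6-hydroxy-3,5,7-trimethylnona-2,8-dienoate | C=C[C@H](C)[C@H](O)[C@H](C)C/C(C)=C/C(=O)OC(C)(C)C | intermediate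
25 | tert-butyl (2E,5R,6R,7S)-6-[(tert-butyldimethylsilyl)oxy]-3,5,7-trimethylnona-2,8-dienoate | C=C[C@H](C)[C@H](O[Si](C)(C)C(C)(C)C)[C@H](C)C/C(C)=C/C(=O)OC(C)(C)C | intermediate
26 | vicinal diol from dihydroxylation of the vinyl group of 25 (both C17 epimers; other centres as in 25) | OCC(O)[C@H](C)[C@H](O[Si](C)(C)C(C)(C)C)[C@H](C)C/C(C)=C/C(=O)OC(C)(C)C | intermediate
27 | tert-butyl (2E,5R,6R,7R)-6-[(tert-butyldimethylsilyl)oxy]-3,5,7-trimethyl-8-oxooct-2-enoate | O=C[C@H](C)[C@H](O[Si](C)(C)C(C)(C)C)[C@H](C)C/C(C)=C/C(=O)OC(C)(C)C | intermediate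
28 | (4R)-4-benzyl-1,3-oxazolidin-2-one | O=C1N[C@H](Cc2ccccc2)CO1 | starting material
29 | (4R)-4-benzyl-3-[(2E)-but-2-enoyl]-1,3-oxazolidin-2-one | C/C=C/C(=O)N1[C@H](Cc2ccccc2)COC1=O | intermediate
30 | tert-butyl (2E,5R,6R,7S,8S,9R)-9-{[(4R)-4-benzyl-2-oxo-1,3-oxazolidin-3-yl]carbonyl}-6-[(tert-butyldimethylsilyl)oxy]-8-hydroxy-3,5,7-trimethylundeca-2,10-dienoate | O=C1OC[C@@H](Cc2ccccc2)N1C(=O)[C@H](C=C)[C@@H](O)[C@H](C)[C@H](O[Si](C)(C)C(C)(C)C)[C@H](C)C/C(C)=C/C(=O)OC(C)(C)C | intermediate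
31 | tert-butyl (2E,5R,6R,7S,8R,9S)-6-[(tert-butyldimethylsilyl)oxy]-8-hydroxy-9-(hydroxymethyl)-3,5,7-trimethylundeca-2,10-dienoate | OC[C@H](C=C)[C@@H](O)[C@H](C)[C@H](O[Si](C)(C)C(C)(C)C)[C@H](C)C/C(C)=C/C(=O)OC(C)(C)C | intermediate
32 | tert-butyl (2E,5R,6R,7S,8R,9S)-6-[(tert-butyldimethylsilyl)oxy]-9-{[(tert-butyldimethylsilyl)oxy]methyl}-8-hydroxy-3,5,7-trimethylundeca-2,10-dienoate | CC(C)(C)[Si](C)(C)OC[C@H](C=C)[C@@H](O)[C@H](C)[C@H](O[Si](C)(C)C(C)(C)C)[C@H](C)C/C(C)=C/C(=O)OC(C)(C)C | intermediate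
33 | tert-butyl (2E,5R,6R,7S,8R,9S,10E)-6-[(tert-butyldimethylsilyl)oxy]-9-{[(tert-butyldimethylsilyl)oxy]methyl}-8-hydroxy-3,5,7,11-tetramethyl-12-oxododeca-2,10-dienoate | CC(C)(C)[Si](C)(C)OC[C@H](/C=C(\C)C=O)[C@@H](O)[C@H](C)[C@H](O[Si](C)(C)C(C)(C)C)[C@H](C)C/C(C)=C/C(=O)OC(C)(C)C | intermediate
34 | tert-butyl (2E,5R,6R,7S,8R,9S,10E,12E)-6-[(tert-butyldimethylsilyl)oxy]-9-{[(tert-butyldimethylsilyl)oxy]methyl}-8-hydroxy-13-iodo-3,5,7,11-tetramethyltrideca-2,10,12-trienoate | I/C=C/C(C)=C/[C@@H](CO[Si](C)(C)C(C)(C)C)[C@@H](O)[C@H](C)[C@H](O[Si](C)(C)C(C)(C)C)[C@H](C)C/C(C)=C/C(=O)OC(C)(C)C | intermediate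
35 | trimethylsilyl ester and C17 trimethylsilyl ether of acid 36 (all centres as in 36) | I/C=C/C(C)=C/[C@@H](CO[Si](C)(C)C(C)(C)C)[C@@H](O[Si](C)(C)C)[C@H](C)[C@H](O[Si](C)(C)C(C)(C)C)[C@H](C)C/C(C)=C/C(=O)O[Si](C)(C)C | intermediate
36 | (2E,5R,6R,7S,8R,9S,10E,12E)-6-[(tert-butyldimethylsilyl)oxy]-9-{[(tert-butyldimethylsilyl)oxy]methyl}-8-hydroxy-13-iodo-3,5,7,11-tetramethyltrideca-2,10,12-trienoic acid | I/C=C/C(C)=C/[C@@H](CO[Si](C)(C)C(C)(C)C)[C@@H](O)[C@H](C)[C@H](O[Si](C)(C)C(C)(C)C)[C@H](C)C/C(C)=C/C(=O)O | intermediate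
37 | C11 alkyllithium from 17 (lithium in place of iodine; all centres as in 17) | CCC(=C/[C@H](C)C[Li])/C=C/[C@H]1OC(OC(C)C)C=C[C@@H]1C | intermediate
38 | lithium B-methoxy-9-borabicyclo[3.3.1]nonane ate complex carrying the C1–C11 alkyl group of 17 on boron | [Li+].CCC(=C/[C@H](C)C[B-]1(OC)C2CCCC1CCC2)/C=C/[C@H]1OC(OC(C)C)C=C[C@@H]1C | intermediate
39 | (2E,5R,6R,7S,8R,9S,10E,12E,15R,16Z,18E)-6-[(tert-butyldimethylsilyl)oxy]-9-{[(tert-butyldimethylsilyl)oxy]methyl}-17-ethyl-8-hydroxy-3,5,7,11,15-pentamethyl-19-[(2R,3S)-3-methyl-6-(propan-2-yloxy)-3,6-dihydro-2H-pyran-2-yl]nonadeca-2,10,12,16,18-pentaenoic acid | CCC(=C/[C@H](C)C/C=C/C(C)=C/[C@@H](CO[Si](C)(C)C(C)(C)C)[C@@H](O)[C@H](C)[C@H](O[Si](C)(C)C(C)(C)C)[C@H](C)C/C(C)=C/C(=O)O)/C=C/[C@H]1OC(OC(C)C)C=C[C@@H]1C | intermediate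
40 | (2E,5R,6R,7S,8R,9S,10E,12E,15R,16Z,18E)-6-[(tert-butyldimethylsilyl)oxy]-9-{[(tert-butyldimethylsilyl)oxy]methyl}-17-ethyl-8-hydroxy-19-[(2R,3S)-6-hydroxy-3-methyl-3,6-dihydro-2H-pyran-2-yl]-3,5,7,11,15-pentamethylnonadeca-2,10,12,16,18-pentaenoic acid | CCC(=C/[C@H](C)C/C=C/C(C)=C/[C@@H](CO[Si](C)(C)C(C)(C)C)[C@@H](O)[C@H](C)[C@H](O[Si](C)(C)C(C)(C)C)[C@H](C)C/C(C)=C/C(=O)O)/C=C/[C@H]1OC(O)C=C[C@@H]1C | intermediate
41 | (2E,5R,6R,7R,9S,10E,12E,15R,16Z,18E)-6-[(tert-butyldimethylsilyl)oxy]-9-{[(tert-butyldimethylsilyl)oxy]methyl}-17-ethyl-3,5,7,11,15-pentamethyl-19-[(2R,3S)-3-methyl-6-oxo-3,6-dihydro-2H-pyran-2-yl]-8-oxononadeca-2,10,12,16,18-pentaenoic acid | CCC(=C/[C@H](C)C/C=C/C(C)=C/[C@@H](CO[Si](C)(C)C(C)(C)C)C(=O)[C@H](C)[C@H](O[Si](C)(C)C(C)(C)C)[C@H](C)C/C(C)=C/C(=O)O)/C=C/[C@H]1OC(=O)C=C[C@@H]1C | intermediate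
42 | (2E,5R,6R,7R,9S,10E,12E,15R,16Z,18E)-17-ethyl-6-hydroxy-9-(hydroxymethyl)-3,5,7,11,15-pentamethyl-19-[(2R,3S)-3-methyl-6-oxo-3,6-dihydro-2H-pyran-2-yl]-8-oxononadeca-2,10,12,16,18-pentaenoic acid | CCC(=C/[C@H](C)C/C=C/C(C)=C/[C@@H](CO)C(=O)[C@H](C)[C@H](O)[C@H](C)C/C(C)=C/C(=O)O)/C=C/[C@H]1OC(=O)C=C[C@@H]1C | target

**Summary**

Total step count: 28.
Longest linear sequence: 16 steps, from compound 1 through steps 12–17 and 19–24, then steps 25–28.

Steps most likely to fail: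

Step 25. The alkyllithium may be lost by carbolithiation of the diene before it is trapped, the acidic partner may quench the borate, and the β-branched alkyl group may transfer slowly so that β-hydride elimination and protodeboronation compete. The fallback leaves the aqueous borate manifold for an anhydrous organozinc coupling with the acidic protons masked. It sets out from iodide 17 and from the persilylated compound 35, taken before its hydrolytic work-up. Alkyllithium 37 would be transmetalated with ZnCl2 to the C11 alkylzinc chloride of the C1–C11 fragment F1 in THF. Negishi coupling of F1 with 35 under Pd(PPh3)4 in THF would then give the trimethylsilyl ester and C17 trimethylsilyl ether of the coupled acid F2 as the crude product. Methanolic citric acid in the work-up would remove the two trimethylsilyl groups of F2, and the route is rejoined at 39.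

Step 3. The iodo-ylide olefination may give low conversion, erosion of Z selectivity and epimerisation of the α-stereocentre of the aldehyde. The fallback builds the trisubstituted alkene by two palladium-catalysed couplings instead. It sets out from aldehyde 3, which would be converted with CBr4 and PPh3 into tert-butyl{[(2S)-4,4-dibromo-2-methylbut-3-en-1-yl]oxy}diphenylsilane F3 by Corey–Fuchs-type dibromo-olefination. A trans-selective Negishi monoethylation of F3 (EtZnBr, Pd(DPEphos)Cl2, THF) would then give tert-butyl{[(2S,3Z)-4-bromo-2-methylhex-3-en-1-yl]oxy}diphenylsilane F4 with bromine cis to the branched chain. Suzuki–Miyaura coupling of F4 with 8 and acetal hydrolysis, as in step 4, rejoins the route at 10.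

Step 22. Metathesis at the allylically branched terminal alkene may be slow, with catalyst decomposition and self-metathesis of methacrolein taking over. The fallback replaces the metathesis by cleavage and olefination. It sets out from 32, whose vinyl group would be cleaved (OsO4, NaIO4, 2,6-lutidine) to tert-butyl (2E,5R,6R,7S,8S,9S)-6-[(tert-butyldimethylsilyl)oxy]-9-{[(tert-butyldimethylsilyl)oxy]methyl}-8-hydroxy-3,5,7-trimethyl-10-oxodec-2-enoate F5 under buffered conditions. Wittig olefination of F5 with 2-(triphenylphosphoranylidene)propanal in toluene at 80 °C should give the (E)-enal and rejoins the route at 33.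

**Further compounds**

F1 | step 25 | C11 alkylzinc chloride of the C1–C11 fragment (zinc chloride in place of the iodine of 17) | CCC(=C/[C@H](C)C[Zn]Cl)/C=C/[C@H]1OC(OC(C)C)C=C[C@@H]1C
F2 | step 25 | trimethylsilyl ester and C17 trimethylsilyl ether of the coupled acid (acid 39 carrying two trimethylsilyl groups) | CCC(=C/[C@H](C)C/C=C/C(C)=C/[C@@H](CO[Si](C)(C)C(C)(C)C)[C@@H](O[Si](C)(C)C)[C@H](C)[C@H](O[Si](C)(C)C(C)(C)C)[C@H](C)C/C(C)=C/C(=O)O[Si](C)(C)C)/C=C/[C@H]1OC(OC(C)C)C=C[C@@H]1C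
F3 | step 3 | tert-butyl{[(2S)-4,4-dibromo-2-methylbut-3-en-1-yl]oxy}diphenylsilane | BrC(Br)=C[C@H](C)CO[Si](c1ccccc1)(c1ccccc1)C(C)(C)C
F4 | step 3 | tert-butyl{[(2S,3Z)-4-bromo-2-methylhex-3-en-1-yl]oxy}diphenylsilane | CCC(=C/[C@H](C)CO[Si](c1ccccc1)(c1ccccc1)C(C)(C)C)/Br
F5 | step 22 | tert-butyl (2E,5R,6R,7S,8S,9S)-6-[(tert-butyldimethylsilyl)oxy]-9-{[(tert-butyldimethylsilyl)oxy]methyl}-8-hydroxy-3,5,7-trimethyl-10-oxodec-2-enoate | O=C[C@@H](CO[Si](C)(C)C(C)(C)C)[C@@H](O)[C@H](C)[C@H](O[Si](C)(C)C(C)(C)C)[C@H](C)C/C(C)=C/C(=O)OC(C)(C)C
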